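**Plan**
- Retrosynthesis: the three O–benzyl bonds are cut last. Then, in each outer ring, C1'–C2' and C4'–C5' are cut (four C–C bonds in all), which removes C2'–C3'–C4' as a 2,2-dimethylmalonyl unit. Then the two ArCH2–CH2 bonds are cut (diketone dianion plus benzylic bromide), and finally the benzylic carbons (from formyl groups) and the aryl isobutyryl group.
- Forward: the central ring is finished first (steps 1–5), both diketone chains are attached in one operation (step 6), both outer rings are closed together (step 7), and debenzylation ends the route (step 8).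
- Enabling feature (outer ring numbered C1' = carbon carrying the CH2 bridge, C2' = enol carbon, C3' = CMe2, C4' = ring ketone, C5' = carbon carrying the isobutyryl group, C6' = enol carbon between C5' and C1'): C3' is quaternary and sits between two oxygenated carbons, so C2'–C3'–C4' is a malonyl unit with no acidic hydrogen. C1'–C6'–C5' plus the exocyclic isobutyryl carbonyl is a 1,3-diketone whose terminal α-carbon is C1'.
- Stereochemistry: none has to be set.

Key step: step 7

Remark: the target has no stereocentre and no stereogenic double bond (every C=C is a ring enol bond), so it is achiral and "single enantiomer" reduces to the constitution. All triketone rings are written in the enol tautomer of the target SMILES.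

**Route**

Step 1
Reactants: 1 phloroglucinol; 2 isobutyryl chloride
Product: 3 2-methyl-1-(2,4,6-trihydroxyphenyl)propan-1-one (phlorisobutyrophenone)
Conditions: AlCl3 (3.5 equiv), PhNO2/CH2Cl2, 0 → 50 °C; aq. HCl
Reagents that add atoms: none
Why: Friedel–Crafts C-acylation of phloroglucinol, which should stop after one acyl group because the chelated aryl ketone deactivates the ring towards a second acylium ion.

Step 2
Reactants: 3 phlorisobutyrophenone
Product: 4 2,4,6-trihydroxy-5-(2-methylpropanoyl)benzene-1,3-dicarbaldehyde
Conditions: hexamethylenetetramine (5 equiv), TFA, 90 °C; then 3 M HCl, 90 °C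
Reagents that add atoms: hexamethylenetetramine, C1N2CN3CN1CN(C2)C3; water, O
Why: Duff formylation, in which the two remaining ring CH positions, each activated by three hydroxyl groups, are attacked by the iminium ions from protonated hexamine (as in the exhaustive formylation of phloroglucinol) and acid hydrolysis releases the aldehydes.

Step 3
Reactants: 4 diformyl phlorisobutyrophenone
Product: 5 2,4,6-tris(benzyloxy)-5-(2-methylpropanoyl)benzene-1,3-dicarbaldehyde
Conditions: BnBr (4.5 equiv), K2CO3 (5 equiv), DMF, 60 °C
Reagents that add atoms: benzyl bromide, BrCc1ccccc1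
Why: Williamson O-alkylation of the three phenoxides, where the fully substituted ring excludes C-benzylation and warming in DMF should overcome the chelation of each hydroxyl to its neighbouring carbonyl groups.

Step 4
Reactants: 5 tris(benzyloxy) dialdehyde
Product: 6 1-[2,4,6-tris(benzyloxy)-3,5-bis(hydroxymethyl)phenyl]-2-methylpropan-1-one
Conditions: NaBH4 (1.1 equiv), THF/MeOH, −10 → 0 °C
Reagents that add atoms: none
Why: chemoselective borohydride reduction, the two aldehydes being reduced much faster than the di-ortho-substituted aryl ketone that is also shielded by its isopropyl group.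

Step 5
Reactants: 6 diol
Product: 7 1-[2,4,6-tris(benzyloxy)-3,5-bis(bromomethyl)phenyl]-2-methylpropan-1-one
Conditions: CBr4 (2.4 equiv), PPh3 (2.4 equiv), CH2Cl2, 0 °C; used at once
Reagents that add atoms: carbon tetrabromide, BrC(Br)(Br)Br
Why: Appel reaction, which converts both benzylic alcohols into bromides under neutral conditions that spare the benzyl ethers, and the hexasubstituted ring offers no free position for Friedel–Crafts self-condensation.

Step 6
Reactants: 7 dibromide; 8 5-methylhexane-2,4-dione (2.6 equiv)
Product: 9 7,7'-[2,4,6-tris(benzyloxy)-5-(2-methylpropanoyl)-1,3-phenylene]bis(2-methylheptane-3,5-dione)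
Conditions: 8, LDA (5.2 equiv), THF, −78 → 0 °C; then 7, −78 → 0 °C; 1 M HCl
Reagents that add atoms: none
Why: Hauser-type terminal alkylation of a β-diketone dianion, in which the CH2 carbanion (formed at the methyl group and not at the isopropyl methine) is the most nucleophilic site and displaces each benzylic bromide by SN2.

Step 7
Reactants: 9 bis(β-diketone); 10 dimethyl 2,2-dimethylmalonate (2.5 equiv)
Product: 12 tri-O-benzyl onind, via bis(triketo ester) 11 (not isolated)
Conditions: LDA (5.2 equiv), THF, −78 → 0 °C; then 10, −78 °C → rt, then 60 °C; 1 M HCl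
Reagents that add atoms: none
Why: Proposed new method: LDA should convert both β-diketones of 9 into dianions (the fifth equivalent is taken up by the hindered aryl isopropyl ketone, whose enolate is a spectator), and in each arm the more basic terminal carbanion at C1' (the chain CH2, deprotonated in preference to the isopropyl methine) adds to one ester of 10 to form C1'–C2' and give 11, after which the released methoxide relays the charge so that the doubly stabilised C5' enolate attacks the second ester and forms C4'–C5'. The closest known reactions are the terminal acylation of β-diketone dianions by esters and the Claisen (Dieckmann-type) cyclisation of 3,5,7-triketo esters to acylphloroglucinols. Each of the two rings closes in a 6-exo-trig Dieckmann mode, and no stereocentre arises because C1' and C5' end as enol carbons. The step needs terminal over central attack in the first acylation, which the higher basicity of the terminal carbanion secures, and C- over O-acylation in the closure, which is secured because an enol lactone is reopened by methoxide whereas the C-acylated ring is trapped as a non-electrophilic acyltrione dianion. Compound 10 has no α-hydrogen to quench the dianion, and the quaternary C3' blocks the competing aldol aromatisation of the triketo ester.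

Step 8
Reactants: 12 tri-O-benzyl onind
Product: 13 onind
Conditions: H2 (1 atm), 10% Pd/C, EtOAc/MeOH, rt
Reagents that add atoms: none
Why: catalytic hydrogenolysis of the three aryl benzyl ethers under neutral conditions, which should leave the chelated ketones and the enolised triketone double bonds (vinylogous acids) unreduced.

**Compound list**
1 | phloroglucinol (benzene-1,3,5-triol) | Oc1cc(O)cc(O)c1 | starting material
2 | isobutyryl chloride | CC(C)C(Cl)=O | starting material
3 | 2-methyl-1-(2,4,6-trihydroxyphenyl)propan-1-one | CC(C)C(=O)c1c(O)cc(O)cc1O | intermediate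
4 | 2,4,6-trihydroxy-5-(2-methylpropanoyl)benzene-1,3-dicarbaldehyde | CC(C)C(=O)c1c(O)c(C=O)c(O)c(C=O)c1O | intermediate
5 | 2,4,6-tris(benzyloxy)-5-(2-methylpropanoyl)benzene-1,3-dicarbaldehyde | CC(C)C(=O)c1c(OCc2ccccc2)c(C=O)c(OCc2ccccc2)c(C=O)c1OCc1ccccc1 | intermediate
6 | 1-[2,4,6-tris(benzyloxy)-3,5-bis(hydroxymethyl)phenyl]-2-methylpropan-1-one | CC(C)C(=O)c1c(OCc2ccccc2)c(CO)c(OCc2ccccc2)c(CO)c1OCc1ccccc1 | intermediate
7 | 1-[2,4,6-tris(benzyloxy)-3,5-bis(bromomethyl)phenyl]-2-methylpropan-1-one | CC(C)C(=O)c1c(OCc2ccccc2)c(CBr)c(OCc2ccccc2)c(CBr)c1OCc1ccccc1 | intermediate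
8 | 5-methylhexane-2,4-dione | CC(=O)CC(=O)C(C)C | starting material
9 | 7,7'-[2,4,6-tris(benzyloxy)-5-(2-methylpropanoyl)-1,3-phenylene]bis(2-methylheptane-3,5-dione) | CC(C)C(=O)c1c(OCc2ccccc2)c(CCC(=O)CC(=O)C(C)C)c(OCc2ccccc2)c(CCC(=O)CC(=O)C(C)C)c1OCc1ccccc1 | intermediate
10 | dimethyl 2,2-dimethylmalonate | COC(=O)C(C)(C)C(=O)OC | starting material
11 | dimethyl 4,4'-{[2,4,6-tris(benzyloxy)-5-(2-methylpropanoyl)-1,3-phenylene]bis(methylene)}bis(2,2,8-trimethyl-3,5,7-trioxononanoate), present as its polyenolate with configurationally labile C4 centres | CC(C)C(=O)c1c(OCc2ccccc2)c(CC(C(=O)C(C)(C)C(=O)OC)C(=O)CC(=O)C(C)C)c(OCc2ccccc2)c(CC(C(=O)C(C)(C)C(=O)OC)C(=O)CC(=O)C(C)C)c1OCc1ccccc1 | intermediate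
12 | tri-O-benzyl onind (central ring 2,4,6-tris(benzyloxy), both outer rings as in the target) | CC(C)C(=O)C1=C(O)C(Cc2c(OCc3ccccc3)c(CC3=C(O)C(C)(C)C(=O)C(C(=O)C(C)C)=C3O)c(OCc3ccccc3)c(C(=O)C(C)C)c2OCc2ccccc2)=C(O)C(C)(C)C1=O | intermediate
13 | onind | CC(C)C(=O)C1=C(O)C(Cc2c(O)c(CC3=C(O)C(C)(C)C(=O)C(C(=O)C(C)C)=C3O)c(O)c(C(=O)C(C)C)c2O)=C(O)C(C)(C)C1=O | target

**Count**
Total steps: 8. Longest linear sequence: 8 steps (1 → 13).

**Steps most likely to fail**

Step 7 (proposed new method). The secondary terminal carbanion may add only slowly to the hindered, α-quaternary ester. Proton exchange between the polyanionic arms may then leave one arm unacylated, or retro-Claisen cleavage of the open triketo ester may outrun ring closure. The fallback uses the established methylene-bridging of acylphloroglucinols. It sets out from 3, which is C-methylated twice (MeI, NaOMe, MeOH) to isobutyrylfilicinic acid F1. Compound 3 is then condensed with two equivalents of F1 and aqueous formaldehyde in dilute alkali at room temperature, where each hydroxymethylated ring loses water to an enone methide that is captured by the free ring carbon of its partner. This returns to the route at the target 13 and needs no protecting groups.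

Step 3. O-Alkylation may stall at the mono- or dibenzyl stage, because each phenoxide is chelated and flanked by two carbonyl groups, and the aldehydes may degrade on long exposure to base. The fallback protects before the one-carbon units are introduced. It sets out from 3, which is benzylated (BnBr, K2CO3, DMF) to 1-[2,4,6-tris(benzyloxy)phenyl]-2-methylpropan-1-one F2. F2 is brominated at both free ring positions (NBS, MeCN) to the dibromide F3. F3 is vinylated twice by Suzuki–Miyaura coupling (potassium vinyltrifluoroborate, Pd(OAc)2/SPhos, K2CO3, toluene/H2O) to the divinyl compound F4. Lemieux–Johnson cleavage (cat. OsO4, NaIO4, 2,6-lutidine, dioxane/H2O) then returns to the route at 5.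

Step 6. The electron-rich benzylic bromide may ionise and lose an ortho benzyl group through an o-quinone methide before SN2 takes place. Proton transfer from the aryl ketone may also quench the dianion, so that alkylation stops after one arm. The fallback avoids the halide altogether. It sets out from 5, which undergoes a boron-mediated aldol condensation with 8 at its methyl group (B2O3, B(OBu)3, n-BuNH2, EtOAc, 70 °C, then dilute HCl; the curcuminoid method) to the bis(enone) F5, (1E,1'E)-1,1'-[2,4,6-tris(benzyloxy)-5-(2-methylpropanoyl)-1,3-phenylene]bis(6-methylhept-1-ene-3,5-dione). Hydrogenation of the two C=C bonds over Pd/C poisoned with diphenyl sulfide, which spares benzyl ethers and ketones, returns to the route at 9.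

**Further compounds**
F1 | step 7 | isobutyrylfilicinic acid (2-(2-methylpropanoyl)-4,4-dimethylcyclohexane-1,3,5-trione, enol form) | CC(C)C(=O)C1=C(O)C=C(O)C(C)(C)C1=O
F2 | step 3 | 1-[2,4,6-tris(benzyloxy)phenyl]-2-methylpropan-1-one | CC(C)C(=O)c1c(OCc2ccccc2)cc(OCc2ccccc2)cc1OCc1ccccc1
F3 | step 3 | 1-[2,4,6-tris(benzyloxy)-3,5-dibromophenyl]-2-methylpropan-1-one | CC(C)C(=O)c1c(OCc2ccccc2)c(Br)c(OCc2ccccc2)c(Br)c1OCc1ccccc1
F4 | step 3 | 1-[2,4,6-tris(benzyloxy)-3,5-diethenylphenyl]-2-methylpropan-1-one | CC(C)C(=O)c1c(OCc2ccccc2)c(C=C)c(OCc2ccccc2)c(C=C)c1OCc1ccccc1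
F5 | step 6 | (1E,1'E)-1,1'-[2,4,6-tris(benzyloxy)-5-(2-methylpropanoyl)-1,3-phenylene]bis(6-methylhept-1-ene-3,5-dione) | CC(C)C(=O)c1c(OCc2ccccc2)c(/C=C/C(=O)CC(=O)C(C)C)c(OCc2ccccc2)c(/C=C/C(=O)CC(=O)C(C)C)c1OCc1ccccc1
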